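**Compound numbers used throughout:** 1 (S)-2-methylbutanoic acid; 2 (S)-2-methylbutanoyl chloride; 3 galangin; 4 galangin tris[(S)-2-methylbutanoate]; 5 silyl enol ether formed in the reduction; 6 the 2,3-cis (2R,3S) triester; 7 the 2,3-trans (2R,3R) triester; 8 the target.

## Analysis of the target

Compound 8 is a 2-phenylchroman-4-one. Ring A is a phloroglucinol-type benzene with free phenols at C5 and C7, ring C is a dihydropyranone, ring B is an unsubstituted phenyl on C2, and O3 carries an (S)-2-methylbutanoyl group. There are three stereocentres: C2 (R) and C3 (R) are adjacent on ring C and trans (phenyl and acyloxy both equatorial), and the α-carbon of the acyl chain (S) is remote and independent of them. C3–H lies α to the C4 ketone and to an acyloxy oxygen, so it epimerises through the enol or enolate; that same enolate can expel the O1 phenoxide (retro-oxa-Michael), which would erase C2. The O3 ester sits on an α-keto carbinol and is more labile than an ordinary alkyl ester, the dihydro ring is easily dehydrogenated back to the flavonol, and the acyl α-centre can be lost through a ketene when the acid is activated. The difficulty is therefore threefold: absolute control at C2 on a ring whose only handle is the neighbouring carbonyl, the trans relation at an epimerisable centre, and acylation of exactly one of three hydroxyls. The strategy rests on one feature: C2 and C3 are the only sp3 atoms of ring C and each bears one hydrogen. Removing those two hydrogens leaves the flat C2=C3 pyranone of a flavonol whose carbon skeleton and oxygen pattern (O3, O5, O7, bare ring B) are exactly those of galangin (3).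

## Retrosynthetic reasoning

**8 ⇒ 7 (two aryl ester C–O bonds at O5 and O7).** The free phenols of 8 are traced back to the same ester that sits on O3, so the precursor is the uniform triester 7. The cut is made here because, once C3 is sp3, O3 carries an alkyl ester while O5 and O7 carry aryl esters with far better leaving groups. That difference is what lets one acyl group be kept and two be removed without any selective protection. The forward reaction must cleave two aryl esters under near-neutral conditions and leave the O3 ester, C2 and C3 untouched.

**7 ⇒ 4 (the C2–H and C3–H bonds, by way of 6 and 5).** Taking one hydrogen from each of C2 and C3 turns 7 into the achiral-ring flavonol triester 4. No skeletal bond is cut, so every carbon and oxygen of the ring system is already in place, and both ring stereocentres arise in one operation. In the forward sense a chiral copper hydride catalyst, turned over by a hydrosilane, has to deliver hydride to one face of C2 and leave the C4 oxygen as enol ether 5. Protonation of 5 at C3 on the face away from the C2 phenyl would put the acyloxy group cis to phenyl (6), so the trans relation of 7 cannot be counted on kinetically. It is planned as the result of a deliberate equilibration at C3, where trans is the expected diequatorial minimum. The three acyl groups also serve the reduction: they shut off the donation of O3, O5 and O7 into the pyranone and make C2 a better hydride acceptor than it is in 3.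

**4 ⇒ 3 + 2 (three ester C–O bonds).** Three molecules of 2 are joined to the three hydroxyls of 3. Exhaustive acylation needs no regiocontrol; it only has to be forcing enough for the chelated 5-OH and mild enough not to racemise the acyl α-centre.

**2 ⇒ 1 (C–Cl bond).** The acid chloride comes from the commercial acid 1 under base-free conditions that leave its stereocentre alone.

## Alternatives that were turned down

Alternative 1: Cut C4–C4a at the flavan oxidation level (C4 as CH2) and add the ketone later.
- Forward key step: the aryl glycidyl-type ether A2, 1,3-bis(benzyloxy)-5-{(R)-[(2S)-oxiran-2-yl](phenyl)methoxy}benzene, is treated with BF3·OEt2 in hexafluoroisopropanol. The ring A carbon ortho to the ether oxygen attacks the epoxide CH2 (6-endo Friedel–Crafts alkylation) and closes ring C as the trans flavan-3-ol A1.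
- For: both stereocentres are already present in A2, which would come from an epoxy alcohol made by reliable asymmetric epoxidation, and the cyclisation touches neither. Absolute and relative configuration are therefore more secure than in the chosen route; on this point Alternative 1 is the stronger.
- Against: A1 is two oxidation levels short at C4. After esterifying O3, the C4 methylene would have to be oxidised to a ketone next to C2–H, which is benzylic and α to the ring oxygen and is the more easily abstracted hydrogen. Over-oxidation towards the flavone level, attack on the electron-rich ring A and loss of C2 are to be expected.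
- Further costs: the aryl ether of A2 must be made with clean inversion at a benzylic carbinol, the Lewis acid may steer the arene to the internal epoxide carbon (5-exo), and the benzyl ethers must finally be hydrogenolysed next to a benzylic C2–O bond. The sequence would run to about nine steps.
- Comparison: the chosen route has the C4 carbonyl from the first compound and needs four steps. It pays for this with a stereo-defining step that has no direct precedent.

Alternative 2: Cut the C3–O bond.
- Forward key step: (2S)-pinocembrin A6 is bis-silylated and converted into its enol silane A4. The derived low-temperature enolate attacks a peroxide oxygen of bis[(S)-2-methylbutanoyl] peroxide A5 on the face away from the C2 phenyl, giving the bis-silyl ether A3 of the target.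
- For: C2 is taken from an existing compound and not created. The electrophile arrives anti to phenyl, so the trans relation is the kinetic outcome. Here Alternative 2 has the better-founded diastereocontrol, because in the chosen route the kinetic event at C3 (protonation) points the wrong way and an equilibration is needed. The ester is installed in the bond-forming step, so no chemoselective deacylation is required.
- Against: A5 is a secondary-alkyl diacyl peroxide, which decarboxylates readily and is a handling hazard. Enolates also attack diacyl peroxides at the carbonyl carbon (plain acylation), and oxygen transfer of this kind is established mainly for aroyl peroxides. A free flavanone enolate can open ring C by expelling the O1 phenoxide, which would racemise C2. Silylating the chelated 5-OH is sluggish and the peri silyl ether is labile. Enantiopure A6 is itself a costly input.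
- Comparison: step count is similar (four to five plus the peroxide). The chosen route offers a cheap achiral-ring starting material, no peroxide, and no strongly basic enolate of the finished ring system.

Alternative 3: Cut the C2–C1′ bond.
- Forward key step: phenylboronic acid A9 adds to C2 of the 3-acyloxychromone A8 under a chiral diene complex of monovalent rhodium made from [RhCl(C2H4)2]2. The rhodium enolate is protonated at C3 to give the dibenzyl ether A7 of the target.
- For: rhodium–diene conjugate arylation of chromones to flavanones is an established enantioselective reaction. Face selectivity at C2 therefore has closer precedent than the copper hydride step chosen here; on this point Alternative 3 is stronger. It is also convergent in ring B.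
- Against: A8 carries an acyloxy group on the α-carbon C3, and α-substituted, electron-richer acceptors insert poorly into aryl–rhodium bonds. The aqueous base normally used in such additions threatens the enol ester. C3 is again set by protonation, so the cis/trans question is not avoided. A8 is not commercial: its 3-oxygenated chromone core must be built over several steps from a protected phloroglucinol ketone. The benzyl ethers then have to be removed by hydrogenolysis beside the benzylic C2–O bond. About eight steps result.
- Comparison: the chosen strategy buys all fifteen skeletal carbons and all ring oxygens in 3 and only has to add hydrogen.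

Key step: step 3

**Remarks.**
- Acid 1 and galangin 3 are taken as commercial.
- The sense of induction of the ligand cannot be derived for this substrate. DTBM-SEGPHOS, i.e. 5,5′-bis[bis(3,5-di-tert-butyl-4-methoxyphenyl)phosphino]-4,4′-bi-1,3-benzodioxole, is used as the enantiomer with which hydride is found to go to the Si face of C2.
- Step 2 consumes three molecules of 2 for each molecule of 3: one stands on the Reactants line and the other two are entered under "Reagents that add atoms".

## Route

Step 1
Reactants: 1 (S)-2-methylbutanoic acid
Product: 2 (S)-2-methylbutanoyl chloride
Conditions: (COCl)2 (1.2 equiv), DMF (cat.), CH2Cl2, 0 °C → rt; distillation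
Reagents that add atoms: oxalyl chloride, O=C(Cl)C(=O)Cl
Why: Acid chloride formation through the Vilsmeier-type chloroiminium species; the medium is base-free, so the α-carbon is not enolised and should stay (S).

Step 2
Reactants: 3 galangin (3,5,7-trihydroxy-2-phenyl-4H-chromen-4-one); 2 (S)-2-methylbutanoyl chloride (one molecule for each of the three hydroxyls)
Product: 4 galangin 3,5,7-tris[(S)-2-methylbutanoate] (4-oxo-2-phenyl-4H-chromene-3,5,7-triyl tris[(2S)-2-methylbutanoate])
Conditions: 2 (4.5 equiv), pyridine, DMAP (0.2 equiv), CH2Cl2, 0 °C → rt
Reagents that add atoms: (S)-2-methylbutanoyl chloride 2 (the second and third molecule that are incorporated), CC[C@H](C)C(=O)Cl.CC[C@H](C)C(=O)Cl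
Why: DMAP-catalysed O-acylation of all three hydroxyls, each taking one acyl group from one molecule of 2; the hydrogen-bonded 5-OH is slowest and is the reason for excess 2 and the acyl-transfer catalyst. Pyridine is too weak a base to make the ketene from 2 at a useful rate at this temperature, so the acyl α-centres should be retained.

Step 3
Reactants: 4 galangin 3,5,7-tris[(S)-2-methylbutanoate]
Product: 7 (2R,3R)-pinobanksin 3,5,7-tris[(S)-2-methylbutanoate], via silyl enol ether 5 (not isolated), via C3-epimeric cis triester 6 (not isolated)
Conditions: Cu(OAc)2·H2O (5 mol %), DTBM-SEGPHOS (5.5 mol %; the antipode that gives the 2R configuration), (EtO)2MeSiH (3 equiv), toluene, 0 °C → rt; then AcOH, THF/H2O, 0 °C; crude, DBU (0.1 equiv), CH2Cl2, 0 °C, then AcOH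
Reagents that add atoms: none
Why: Proposed new method: a bisphosphine-bound monovalent copper hydride, formed from Cu(OAc)2 and the silane, should add across the polarised C2=C3 bond with hydride going to the β-carbon C2 and copper to the C3/O4 enolate, which σ-bond metathesis with the silane turns into enol ether 5 and fresh copper hydride; the closest known reaction types are the asymmetric copper hydride 1,4-reduction of β,β-disubstituted cyclic enones and the asymmetric hydrogenation of chromones and flavones to chromanones and flavanones, neither yet shown on the tetrasubstituted double bond of a 3-acyloxyflavone. No ring is closed and no skeletal bond is formed. C2 is set by the catalyst, whose ligand pocket must pass hydride to the Si face of C2 (O1 > C3 > C1′) to give 2R, and the three remote (S)-acyl centres are not expected to override it. The step needs 1,4- over 1,2-selectivity at C4 and intact esters: the three acyl groups remove the donation of O3, O5 and O7 into the pyranone and so raise the electrophilicity of C2, and the absence of an alcohol additive keeps the product masked as 5 until work-up, so its ketone never meets the hydride. Hydrolysis of 5 protonates C3 mainly on the face away from the C2 phenyl, which places the acyloxy group cis to phenyl (6), so C3 is set by thermodynamic control: catalytic DBU enolises the α-acyloxy ketone until the diequatorial 2,3-trans isomer 7 (3R) prevails. C2 carries no acidic hydrogen and should be untouched as long as the enolate is reprotonated faster than it opens ring C.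

Step 4
Reactants: 7 (2R,3R)-pinobanksin 3,5,7-tris[(S)-2-methylbutanoate]
Product: 8 (2R,3R)-pinobanksin 3-O-[(S)-2-methylbutanoate] ((2R,3R)-5,7-dihydroxy-4-oxo-2-phenyl-3,4-dihydro-2H-chromen-3-yl (2S)-2-methylbutanoate), the target
Conditions: NH4OAc (10 equiv), MeOH/THF/H2O, rt
Reagents that add atoms: none
Why: Chemoselective deacylation of aryl esters by ammonium acetate in aqueous methanol, a known aryl-over-alkyl ester cleavage; the ring A aryloxides, activated by the ortho and para C4 carbonyl, are far better leaving groups than the secondary alkoxide at C3. The medium is close to neutral, so C2, C3 and the acyl α-centre should not be disturbed.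

## Compound list

1 | (S)-2-methylbutanoic acid | CC[C@H](C)C(=O)O | starting material
2 | (S)-2-methylbutanoyl chloride | CC[C@H](C)C(=O)Cl | intermediate
3 | galangin (3,5,7-trihydroxy-2-phenyl-4H-chromen-4-one) | O=c1c(O)c(-c2ccccc2)oc2cc(O)cc(O)c12 | starting material
4 | galangin 3,5,7-tris[(S)-2-methylbutanoate] | CC[C@H](C)C(=O)Oc1c(-c2ccccc2)oc2cc(OC(=O)[C@@H](C)CC)cc(OC(=O)[C@@H](C)CC)c2c1=O | intermediate
5 | (2R)-4-[diethoxy(methyl)silyloxy]-2-phenyl-2H-chromene-3,5,7-triyl tris[(S)-2-methylbutanoate], formed in the flask in step 3 | CC[C@H](C)C(=O)OC1=C(O[Si](C)(OCC)OCC)c2c(OC(=O)[C@@H](C)CC)cc(OC(=O)[C@@H](C)CC)cc2O[C@@H]1c1ccccc1 | intermediate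
6 | (2R,3S)-4-oxo-2-phenyl-3,4-dihydro-2H-chromene-3,5,7-triyl tris[(S)-2-methylbutanoate] (2,3-cis), formed in the flask in step 3 | CC[C@H](C)C(=O)O[C@@H]1C(=O)c2c(OC(=O)[C@@H](C)CC)cc(OC(=O)[C@@H](C)CC)cc2O[C@@H]1c1ccccc1 | intermediate
7 | (2R,3R)-pinobanksin 3,5,7-tris[(S)-2-methylbutanoate] (2,3-trans) | CC[C@H](C)C(=O)O[C@H]1C(=O)c2c(OC(=O)[C@@H](C)CC)cc(OC(=O)[C@@H](C)CC)cc2O[C@@H]1c1ccccc1 | intermediate
8 | (2R,3R)-pinobanksin 3-O-[(S)-2-methylbutanoate] | CC[C@H](C)C(=O)O[C@H]1C(=O)c2c(O)cc(O)cc2O[C@@H]1c1ccccc1 | target

## Step count and least certain steps

Total: 4 steps. Longest linear sequence: 4 steps (1 → 2 → 4 → 7 → 8); galangin 3 enters at step 2.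

**Step 3 (key step, the proposed new method).** Several things may go wrong. Hydride transfer may fail, because C2=C3 is tetrasubstituted and part of a vinylogous ester, so the hydride may not add at all or may add 1,2 to C4. Facial discrimination at C2 may be poor. The copper enolate oxygen may pick up an acyl group from O5 (peri) or O3 before it is silylated. During the base equilibration the enolate may open ring C by loss of the O1 phenoxide, which would erode C2, or may undergo the same acyl shift.

Fallback, from 4, returning at 7: heterogeneous hydrogenation of 4 (H2, 1 atm, Pd/C, EtOAc, stopped after one equivalent) is a known way to saturate the C2=C3 bond of chromones and flavones. It adds both hydrogens to one face and would give the 2,3-cis triester as two diastereomers, compound 6 and the (2S,3R)-cis triester F1; they are diastereomers and not enantiomers because all three acyl groups are (S). Equilibration at C3 would then convert them into 7 and the (2S,3S)-trans triester F2, with catalytic DBU as the first choice and TsOH in warm toluene if base causes acyl migration. 7 and F2 would be separated by preparative HPLC or crystallisation, and 7 continues with step 4. The price is half of the material and a separation that depends on remote stereocentres.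

**Step 4.** The aryl esters are α-branched and may cleave slowly, while the O3 ester, activated by the adjacent ketone, may start to cleave before the second aryl ester is gone. Prolonged exposure could also allow air dehydrogenation towards the flavonol.

Fallback, from 7, returning at 8: all three acyl groups are removed (K2CO3, MeOH, N2, 0 °C) to give (2R,3R)-pinobanksin F3. The most acidic phenol is silylated (TBSCl, imidazole, DMF, 0 °C) to give 7-O-TBS-pinobanksin F4. The secondary 3-OH is then acylated with 2 (pyridine, CH2Cl2, 0 °C), the chelated 5-OH being inert under these conditions, to give the 3-O-[(S)-2-methylbutanoyl]-7-O-TBS compound F5. Cleavage of the aryl silyl ether (HF·pyridine, THF, 0 °C) reaches 8.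

**Step 2.** Acylation of the chelated 5-OH may stall at the 3,7-diester, and forcing it raises the chance of ketene formation from 2 and partial loss of the acyl (S)-configuration.

Fallback, from 1 and 3, returning at 4: acid 1 is dehydrated with DCC (0.5 equiv, CH2Cl2) to (S)-2-methylbutanoic anhydride F6, the urea is filtered off, and 3 is acylated with F6 (DMAP, pyridine, rt → 40 °C). An anhydride transfers its acyl group through the acylpyridinium ion without a ketene pathway of practical weight.

## Further compounds

F1 | step 3 | (2S,3R)-4-oxo-2-phenyl-3,4-dihydro-2H-chromene-3,5,7-triyl tris[(S)-2-methylbutanoate] (2,3-cis) | CC[C@H](C)C(=O)O[C@H]1C(=O)c2c(OC(=O)[C@@H](C)CC)cc(OC(=O)[C@@H](C)CC)cc2O[C@H]1c1ccccc1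
F2 | step 3 | (2S,3S)-4-oxo-2-phenyl-3,4-dihydro-2H-chromene-3,5,7-triyl tris[(S)-2-methylbutanoate] (2,3-trans) | CC[C@H](C)C(=O)O[C@@H]1C(=O)c2c(OC(=O)[C@@H](C)CC)cc(OC(=O)[C@@H](C)CC)cc2O[C@H]1c1ccccc1
F3 | step 4 | (2R,3R)-pinobanksin ((2R,3R)-3,5,7-trihydroxy-2-phenylchroman-4-one) | O[C@H]1C(=O)c2c(O)cc(O)cc2O[C@@H]1c1ccccc1
F4 | step 4 | (2R,3R)-7-(tert-butyldimethylsilyloxy)-3,5-dihydroxy-2-phenylchroman-4-one | O[C@H]1C(=O)c2c(O)cc(O[Si](C)(C)C(C)(C)C)cc2O[C@@H]1c1ccccc1
F5 | step 4 | (2R,3R)-7-(tert-butyldimethylsilyloxy)-5-hydroxy-4-oxo-2-phenylchroman-3-yl (S)-2-methylbutanoate | CC[C@H](C)C(=O)O[C@H]1C(=O)c2c(O)cc(O[Si](C)(C)C(C)(C)C)cc2O[C@@H]1c1ccccc1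
F6 | step 2 | (S)-2-methylbutanoic anhydride | CC[C@H](C)C(=O)OC(=O)[C@@H](C)CC
A1 | alternative 1 | (2R,3S)-5,7-bis(benzyloxy)-2-phenylchroman-3-ol | O[C@H]1Cc2c(OCc3ccccc3)cc(OCc3ccccc3)cc2O[C@@H]1c1ccccc1
A2 | alternative 1 | 1,3-bis(benzyloxy)-5-{(R)-[(2S)-oxiran-2-yl](phenyl)methoxy}benzene | O1C[C@H]1[C@H](Oc1cc(OCc2ccccc2)cc(OCc2ccccc2)c1)c1ccccc1
A3 | alternative 2 | (2R,3R)-5,7-bis(tert-butyldimethylsilyloxy)-4-oxo-2-phenylchroman-3-yl (S)-2-methylbutanoate | CC[C@H](C)C(=O)O[C@H]1C(=O)c2c(O[Si](C)(C)C(C)(C)C)cc(O[Si](C)(C)C(C)(C)C)cc2O[C@@H]1c1ccccc1
A4 | alternative 2 | (2S)-5,7-bis(tert-butyldimethylsilyloxy)-2-phenyl-4-(trimethylsilyloxy)-2H-chromene | C[Si](C)(C)OC1=C[C@@H](c2ccccc2)Oc2cc(O[Si](C)(C)C(C)(C)C)cc(O[Si](C)(C)C(C)(C)C)c12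
A5 | alternative 2 | bis[(S)-2-methylbutanoyl] peroxide | CC[C@H](C)C(=O)OOC(=O)[C@@H](C)CC
A6 | alternative 2 | (2S)-pinocembrin | O=C1C[C@@H](c2ccccc2)Oc2cc(O)cc(O)c21
A7 | alternative 3 | (2R,3R)-5,7-bis(benzyloxy)-4-oxo-2-phenylchroman-3-yl (S)-2-methylbutanoate | CC[C@H](C)C(=O)O[C@H]1C(=O)c2c(OCc3ccccc3)cc(OCc3ccccc3)cc2O[C@@H]1c1ccccc1
A8 | alternative 3 | 5,7-bis(benzyloxy)-4-oxo-4H-chromen-3-yl (S)-2-methylbutanoate | CC[C@H](C)C(=O)Oc1coc2cc(OCc3ccccc3)cc(OCc3ccccc3)c2c1=O
A9 | alternative 3 | phenylboronic acid | OB(O)c1ccccc1
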